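The dienone ring (C3a, C4, C5, C6, C7, C7a) is annulated onto a stereodefined γ-lactone (O1, C2, C3, C3a, C7a). The vinylogous ester O1–C7a=C7–C6=O is read as the Wittig product of the lactone carbonyl C7a, and C4–C5 as an aldol bond: the γ-carbanion of a β-keto phosphorus ylide (C5–C6–C7) adds to a formyl group on C3a, the ylide carbon then olefinates C7a, and dehydration gives the ring in one pot. The annulation is run with the allyl group on quaternary C3a (set anti to the C3 methyl); a final suprafacial Cope shift moves it to C5 and so relays the configuration to that remote centre.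

Key step: step 7

Remark: benzofuran numbering of the target (O1, C2, C3, C3a, C4, C5, C6, C7, C7a) is used for all intermediates; ylide 11 is assumed not to be commercial and is made in step 6.

Step 1
Reactants: 1 3,4-dimethoxybenzaldehyde; 2 (E)-but-2-ene
Product: 3 (1R,2R)-1-(3,4-dimethoxyphenyl)-2-methylbut-3-en-1-ol (anti)
Conditions: 2, t-BuOK, n-BuLi, THF, −45 °C; (+)-Ipc2BOMe [from (−)-α-pinene], −78 °C; BF3·OEt2; 1, −78 °C; NaOH, H2O2
Reagents that add atoms: none
Why: Brown asymmetric crotylboration, in which the (E)-crotylborane reacts through a chair Zimmerman–Traxler transition state to give the anti adduct and the isopinocampheyl groups of the (−)-α-pinene series direct attack to the aldehyde face that gives the (1R) carbinol, so that C2 and C3 of the target (R,R, aryl and methyl trans) are set here.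

Step 2
Reactants: 3 (1R,2R)-1-(3,4-dimethoxyphenyl)-2-methylbut-3-en-1-ol
Product: 4 (1R,2R)-1-(3,4-dimethoxyphenyl)-2-methylbutane-1,4-diol
Conditions: 9-BBN, THF, 0 °C to rt; NaOH, H2O2
Reagents that add atoms: hydrogen peroxide, OO
Why: Anti-Markovnikov hydroboration–oxidation of the terminal alkene should give the primary alcohol without touching either stereocentre.

Step 3
Reactants: 4 (1R,2R)-1-(3,4-dimethoxyphenyl)-2-methylbutane-1,4-diol
Product: 6 (4R,5R)-5-(3,4-dimethoxyphenyl)-4-methyloxolan-2-one, via lactol 5 (not isolated)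
Conditions: TEMPO (cat.), PhI(OAc)2, CH2Cl2, rt
Reagents that add atoms: none
Why: Oxidative lactonisation, in which the oxoammonium oxidant takes the primary alcohol selectively, the aldehyde closes onto the benzylic hydroxyl to the lactol and this is oxidised on to the trans γ-lactone with the benzylic oxygen retained as O1.

Step 4
Reactants: 6 (4R,5R)-5-(3,4-dimethoxyphenyl)-4-methyloxolan-2-one
Product: 7 (4R,5R)-5-(3,4-dimethoxyphenyl)-3-(hydroxymethylidene)-4-methyloxolan-2-one
Conditions: NaH, HCO2Et, THF, 0 °C to rt; aq. HCl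
Reagents that add atoms: ethyl formate, CCOC=O
Why: Claisen formylation of the lactone enolate at its only α-methylene (future C3a) gives the stabilised hydroxymethylene lactone, whose new carbon is the future C4.

Step 5
Reactants: 7 (4R,5R)-5-(3,4-dimethoxyphenyl)-3-(hydroxymethylidene)-4-methyloxolan-2-one
Product: 8 (3R,4R,5R)-5-(3,4-dimethoxyphenyl)-4-methyl-2-oxo-3-(prop-2-en-1-yl)oxolane-3-carbaldehyde
Conditions: allyl methyl carbonate, Pd(PPh3)4 (cat.), THF, rt
Reagents that add atoms: allyl methyl carbonate, C=CCOC(=O)OC
Why: Tsuji–Trost allylation under neutral conditions, in which the soft formyl-lactone enolate attacks the π-allylpalladium complex through carbon on the face of planar C3a anti to the adjacent C3 methyl group, which should set the quaternary C3a centre with allyl trans to methyl and cis to aryl.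

Step 6
Reactants: 9 methyltriphenylphosphonium bromide; 10 methyl methoxyacetate
Product: 11 1-methoxy-3-(triphenyl-λ5-phosphanylidene)propan-2-one
Conditions: 9 (2 equiv), n-BuLi (2 equiv), THF, 0 °C; then 10, 0 °C to rt
Reagents that add atoms: none
Why: Acylation of methylenetriphenylphosphorane by the ester, the second equivalent of ylide deprotonating the acylphosphonium salt to the stabilised β-keto ylide.

Step 7
Reactants: 8 (3R,4R,5R)-5-(3,4-dimethoxyphenyl)-4-methyl-2-oxo-3-(prop-2-en-1-yl)oxolane-3-carbaldehyde; 11 1-methoxy-3-(triphenyl-λ5-phosphanylidene)propan-2-one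
Product: 15 (2R,3R,3aR)-2-(3,4-dimethoxyphenyl)-5-methoxy-3-methyl-3a-(prop-2-en-1-yl)-3,3a-dihydro-1-benzofuran-6(2H)-one, via aldol adduct 12 (not isolated), via hydroxy enone 13 (not isolated), via mesylate 14 (not isolated)
Conditions: 11, LDA, THF, −78 °C; then 8, −78 °C; AcOH; PhMe, 90 °C; MsCl, Et3N, 0 °C to rt
Reagents that add atoms: none
Why: LDA removes a proton from the methoxymethylene carbon of 11 (the ylidic CH is not acidic) and the ylide anion adds through this carbon (C5) to the non-enolisable aldehyde C4 of 8 (γ-aldol of a β-keto ylide anion), forming C4–C5; after protonation, the untouched keto-stabilised ylide carbon C7 attacks the lactone carbonyl C7a on heating and the oxaphosphetane collapses to Ph3PO and the enol ether C7=C7a (intramolecular Wittig olefination of an ester carbonyl, the reaction type used for chromones and tetronates), forming C7–C7a without opening the lactone. The six-membered carbocycle closes in the 6-exo-trig mode (ylide carbon onto C7a=O). The carbinol C4 and the methoxy carbon C5 form as mixtures, which is harmless because mesylation and E1cB loss of methanesulfonate (only C5–H is available, C3a being quaternary) turn both into sp2 centres of the C4=C5(OMe)–C6=O enone, while C2, C3 and quaternary C3a are not touched. The selectivity needed is site selectivity (C5 to C4, C7 to C7a); it is secured by the reagent, whose hard γ-carbanion reacts at −78 °C only with the aldehyde while the soft ylide carbon reacts only thermally and can reach only C7a through a six-membered transition state. Ring closure is placed before dehydration so that the C4=C5 geometry is dictated by the ring, and the main competitor is C-acylation of the ylide with expulsion of the O1 alkoxide.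

Step 8
Reactants: 15 (2R,3R,3aR)-2-(3,4-dimethoxyphenyl)-5-methoxy-3-methyl-3a-(prop-2-en-1-yl)-3,3a-dihydro-1-benzofuran-6(2H)-one
Product: 16 (2R,3R,5S)-2-(3,4-dimethoxyphenyl)-5-methoxy-3-methyl-5-(prop-2-en-1-yl)-2,3-dihydro-1-benzofuran-6(5H)-one
Conditions: PhMe (degassed), 110 °C, sealed tube
Reagents that add atoms: none
Why: Thermal Cope rearrangement of the 1,5-diene C5=C4–C3a–CH2–CH=CH2, in which the allyl group can only travel across the ring face on which it already sits (suprafacial on C3a–C4=C5), so that the C3a configuration is transferred to C5 (allyl trans to the C3 methyl, methoxy cis), the shift being driven by relief of the congested quaternary ring-fusion carbon and formation of the linearly conjugated dienone.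

Compound list
1 | 3,4-dimethoxybenzaldehyde | COc1ccc(C=O)cc1OC | starting material
2 | (E)-but-2-ene | C/C=C/C | starting material
3 | (1R,2R)-1-(3,4-dimethoxyphenyl)-2-methylbut-3-en-1-ol | O[C@@H](c1ccc(OC)c(OC)c1)[C@@H](C=C)C | intermediate
4 | (1R,2R)-1-(3,4-dimethoxyphenyl)-2-methylbutane-1,4-diol | O[C@@H](c1ccc(OC)c(OC)c1)[C@@H](CCO)C | intermediate
5 | (4R,5R)-5-(3,4-dimethoxyphenyl)-4-methyloxolan-2-ol (lactol, anomer mixture) | C1C(O)O[C@@H](c2ccc(OC)c(OC)c2)[C@@H]1C | intermediate
6 | (4R,5R)-5-(3,4-dimethoxyphenyl)-4-methyloxolan-2-one (trans lactone) | C1C(=O)O[C@@H](c2ccc(OC)c(OC)c2)[C@@H]1C | intermediate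
7 | (4R,5R)-5-(3,4-dimethoxyphenyl)-3-(hydroxymethylidene)-4-methyloxolan-2-one | OC=C1C(=O)O[C@@H](c2ccc(OC)c(OC)c2)[C@@H]1C | intermediate
8 | (3R,4R,5R)-5-(3,4-dimethoxyphenyl)-4-methyl-2-oxo-3-(prop-2-en-1-yl)oxolane-3-carbaldehyde (allyl cis to aryl, formyl cis to methyl) | C=CC[C@@]1(C=O)C(=O)O[C@@H](c2ccc(OC)c(OC)c2)[C@@H]1C | intermediate
9 | methyltriphenylphosphonium bromide | C[P+](c1ccccc1)(c1ccccc1)c1ccccc1.[Br-] | starting material
10 | methyl methoxyacetate | COCC(=O)OC | starting material
11 | 1-methoxy-3-(triphenyl-λ5-phosphanylidene)propan-2-one | COCC(=O)C=P(c1ccccc1)(c1ccccc1)c1ccccc1 | intermediate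
12 | aldol adduct: (3R,4R,5R)-lactone 8 in which the formyl group has become CH(OH)–CH(OMe)–C(=O)–CH=PPh3 (epimer mixture at the two new side-chain centres) | C=CC[C@@]1(C(O)C(OC)C(=O)C=P(c2ccccc2)(c2ccccc2)c2ccccc2)C(=O)O[C@@H](c2ccc(OC)c(OC)c2)[C@@H]1C | intermediate
13 | (2R,3R,3aR)-2-(3,4-dimethoxyphenyl)-4-hydroxy-5-methoxy-3-methyl-3a-(prop-2-en-1-yl)-3,3a,4,5-tetrahydro-1-benzofuran-6(2H)-one (epimer mixture at C4 and C5) | C=CC[C@@]12C(O)C(OC)C(=O)C=C1O[C@@H](c1ccc(OC)c(OC)c1)[C@@H]2C | intermediate
14 | 4-O-methanesulfonate of 13 | C=CC[C@@]12C(OS(C)(=O)=O)C(OC)C(=O)C=C1O[C@@H](c1ccc(OC)c(OC)c1)[C@@H]2C | intermediate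
15 | (2R,3R,3aR)-2-(3,4-dimethoxyphenyl)-5-methoxy-3-methyl-3a-(prop-2-en-1-yl)-3,3a-dihydro-1-benzofuran-6(2H)-one (3a-allyl trans to 3-methyl) | C=CC[C@@]12C=C(OC)C(=O)C=C1O[C@@H](c1ccc(OC)c(OC)c1)[C@@H]2C | intermediate
16 | (2R,3R,5S)-2-(3,4-dimethoxyphenyl)-5-methoxy-3-methyl-5-(prop-2-en-1-yl)-2,3-dihydro-1-benzofuran-6(5H)-one | C=CC[C@]1(OC)C=C2C(=CC1=O)O[C@@H](c1ccc(OC)c(OC)c1)[C@@H]2C | target

Total step count: 8. Longest linear sequence: 7 steps (steps 1 to 5, 7 and 8); step 6 is a one-step branch.

Steps most likely to fail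

Step 7. The ylide may be C-acylated by the lactone with ring opening (expulsion of the O1 alkoxide) instead of olefinating it, or the lithium aldolate may fragment at the quaternary carbon (retro-aldol or deformylation) before it is quenched. The fallback sets out from 8 and separates the two bond formations with enolate chemistry. A proline-catalysed direct aldol addition of methoxyacetone, which reacts through its more substituted enamine at the methoxy-bearing carbon, gives the β-hydroxy methyl ketone (3R,4R,5R)-3-allyl-5-(3,4-dimethoxyphenyl)-3-(1-hydroxy-2-methoxy-3-oxobutyl)-4-methyloxolan-2-one F1. Silylation with TBSOTf and 2,6-lutidine gives its tert-butyldimethylsilyl ether F2. LiHMDS in THF then forms the methyl-side enolate (kinetic deprotonation away from the methoxy group), which undergoes intramolecular Claisen condensation onto the lactone carbonyl to the ring-opened cyclohexane-1,3-dione F3. HF·pyridine in MeCN removes the silyl group and recloses O1 onto C7a with loss of water. The fallback comes back to the route at 13, which is dehydrated with MsCl and Et3N as in step 7.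

Step 8. The product is itself a 1,5-diene (an ortho-dienone with a C5 allyl group) and may shift onward to the aromatic allyl ether at the temperature the Cope step needs, or the Cope equilibrium may not favour 16. The reaction should be stopped at partial conversion and 15 recycled. The fallback avoids any sigmatropic step and sets out from 7 and 11. O-Methylation of 7 (Me2SO4, K2CO3, acetone) gives (4R,5R)-5-(3,4-dimethoxyphenyl)-3-(methoxymethylidene)-4-methyloxolan-2-one F4. γ-Allylation of the ylide anion of 11 (LDA, then allyl bromide) gives racemic 3-methoxy-1-(triphenyl-λ5-phosphanylidene)hex-5-en-2-one F5. The ylide anion of F5 (LDA, −78 °C) adds to C4 of F4 with loss of methoxide to give the alkylidene lactone ylide F6 in the flask. Ring closure needs the new quaternary carbon cis to the lactone carbonyl, which it should prefer in order to avoid the C3 methyl, with iodine or light equilibration otherwise. Heating in toluene then closes the ring by the same lactone Wittig olefination. This gives 16 together with its C5 epimer (2R,3R,5R)-2-(3,4-dimethoxyphenyl)-5-methoxy-3-methyl-5-(prop-2-en-1-yl)-2,3-dihydro-1-benzofuran-6(5H)-one F7, which is removed by chromatography; the fallback comes back to the route at 16, at the cost of stereocontrol at C5.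

Step 5. The enolate may be allylated on oxygen, the quaternary formyl lactone may lose its formyl group, or the allyl group may enter syn to the C3 methyl. The fallback sets out from 7 and delivers the allyl group intramolecularly. O-Allylation with allyl bromide and K2CO3 in acetone gives the allyl enol ether (4R,5R)-3-[(allyloxy)methylidene]-5-(3,4-dimethoxyphenyl)-4-methyloxolan-2-one F8. A thermal Claisen rearrangement (PhMe, 80 to 110 °C) through a chair transition state on the face of C3a anti to the C3 methyl should then give the C-allyl aldehyde; the fallback comes back to the route at 8.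

Further compounds
F1 | step 7 | (3R,4R,5R)-3-allyl-5-(3,4-dimethoxyphenyl)-3-(1-hydroxy-2-methoxy-3-oxobutyl)-4-methyloxolan-2-one (epimer mixture in the side chain) | C=CC[C@@]1(C(O)C(OC)C(C)=O)C(=O)O[C@@H](c2ccc(OC)c(OC)c2)[C@@H]1C
F2 | step 7 | tert-butyldimethylsilyl ether of F1 | C=CC[C@@]1(C(O[Si](C)(C)C(C)(C)C)C(OC)C(C)=O)C(=O)O[C@@H](c2ccc(OC)c(OC)c2)[C@@H]1C
F3 | step 7 | 4-allyl-5-(tert-butyldimethylsilyloxy)-4-[(1R,2R)-1-(3,4-dimethoxyphenyl)-1-hydroxypropan-2-yl]-6-methoxycyclohexane-1,3-dione (ring-opened Claisen product, configuration at the quaternary carbon as in 8) | C=CC[C@@]1([C@@H](C)[C@@H](O)c2ccc(OC)c(OC)c2)C(O[Si](C)(C)C(C)(C)C)C(OC)C(=O)CC1=O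
F4 | step 8 | (4R,5R)-5-(3,4-dimethoxyphenyl)-3-(methoxymethylidene)-4-methyloxolan-2-one | COC=C1C(=O)O[C@@H](c2ccc(OC)c(OC)c2)[C@@H]1C
F5 | step 8 | 3-methoxy-1-(triphenyl-λ5-phosphanylidene)hex-5-en-2-one (racemic) | C=CCC(OC)C(=O)C=P(c1ccccc1)(c1ccccc1)c1ccccc1
F6 | step 8 | (4R,5R)-5-(3,4-dimethoxyphenyl)-3-[2-methoxy-2-(prop-2-en-1-yl)-3-oxo-4-(triphenyl-λ5-phosphanylidene)butylidene]-4-methyloxolan-2-one (both configurations at the quaternary carbon) | C=CCC(OC)(C=C1C(=O)O[C@@H](c2ccc(OC)c(OC)c2)[C@@H]1C)C(=O)C=P(c2ccccc2)(c2ccccc2)c2ccccc2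
F7 | step 8 | (2R,3R,5R)-2-(3,4-dimethoxyphenyl)-5-methoxy-3-methyl-5-(prop-2-en-1-yl)-2,3-dihydro-1-benzofuran-6(5H)-one (C5 epimer of 16) | C=CC[C@@]1(OC)C=C2C(=CC1=O)O[C@@H](c1ccc(OC)c(OC)c1)[C@@H]2C
F8 | step 5 | (4R,5R)-3-[(allyloxy)methylidene]-5-(3,4-dimethoxyphenyl)-4-methyloxolan-2-one | C=CCOC=C1C(=O)O[C@@H](c2ccc(OC)c(OC)c2)[C@@H]1C
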